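**Retrosynthetic overview**
1. Ring A is the methyl orsellinate ring that carries the CH2, ring B is the central orcinol ring, and ring C is the methyl haematommate-type ring. All three benzene rings are bought intact, so no ring is formed. The B–O–C ether is assembled first and ring A is attached last.
2. Final disconnection: the C–H next to the methyl group of ring B goes back to C–Br, a temporary blocking group.
3. Key disconnection: the bond from the bridging CH2 to the ring B carbon between its two OH groups. Both carbons linked by the CH2 are nucleophilic resorcinol carbons, so ring A is polarity-reversed into its o-quinone methide (from the Mannich base of methyl orsellinate). One protecting-group-free operation then joins the C10 and C17 halves and completes the skeleton with all five phenols, the aldehyde and both esters in place.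
4. Enabling feature: the benzylic carbon on C3 of ring A is flanked by the C2 and C4 hydroxyls, either of which can expel a leaving group to give the quinone methide. Its partner is the ring B carbon flanked by two hydroxyls, the enol carbon of a masked 1,3-diketone.
5. Ether disconnection: SNAr of a Baeyer–Villiger-derived ring B phenol on a ring C fluoride flanked by CHO and CO2Me. The fluoride comes from 3-fluoro-5-methylphenol by bromination, directed metalation/formylation and carbonylation.

Key step: step 11

Assumption: the target has no stereocentre and no configurationally stable axis (its SMILES carries no stereodescriptor), so it is achiral and no step needs stereocontrol.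

Step 1
Reactants: 1 2,4-dihydroxy-6-methylbenzaldehyde
Product: 2 2,4-bis(methoxymethoxy)-6-methylbenzaldehyde
Conditions: NaH (2.4 equiv), MOMCl (2.4 equiv), DMF, 0 °C to rt
Reagents that add atoms: chloromethyl methyl ether (MOMCl), COCCl
Why: Williamson-type O-alkylation of both sodium phenoxides is routine even for the chelated ortho-hydroxyl once NaH has broken its hydrogen bond, and the MOM acetals tolerate the peracid, carbonate and NBS steps that follow.

Step 2
Reactants: 2 2,4-bis(methoxymethoxy)-6-methylbenzaldehyde
Product: 4 2,4-bis(methoxymethoxy)-6-methylphenol, via aryl formate 3 (not isolated)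
Conditions: mCPBA (1.3 equiv), CH2Cl2, 0 °C to rt; crude in MeOH, K2CO3 (cat.), rt
Reagents that add atoms: 3-chloroperbenzoic acid (mCPBA), O=C(OO)c1cccc(Cl)c1
Why: Baeyer–Villiger oxidation of an electron-rich, di-ortho-substituted benzaldehyde proceeds with aryl migration to the formate, which carbonate-catalysed transesterification converts into the free phenol without touching the MOM groups.

Step 3
Reactants: 5 3-fluoro-5-methylphenol
Product: 6 4-bromo-3-fluoro-5-methylphenol
Conditions: NBS (1.0 equiv), MeCN, −10 °C to rt
Reagents that add atoms: N-bromosuccinimide (NBS), O=C1CCC(=O)N1Br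
Why: Electrophilic aromatic bromination of 3,5-disubstituted phenols with NBS in MeCN goes para to the hydroxyl, a position that here is also ortho to the two other ortho/para directors F and CH3.

Step 4
Reactants: 6 4-bromo-3-fluoro-5-methylphenol
Product: 7 2-bromo-1-fluoro-5-(methoxymethoxy)-3-methylbenzene
Conditions: NaH (1.2 equiv), MOMCl (1.2 equiv), THF–DMF, 0 °C to rt
Reagents that add atoms: chloromethyl methyl ether (MOMCl), COCCl
Why: Williamson-type etherification installs a MOM group that is a strong director for the next metalation and later falls together with the other MOM groups.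

Step 5
Reactants: 7 2-bromo-1-fluoro-5-(methoxymethoxy)-3-methylbenzene
Product: 9 3-bromo-2-fluoro-6-(methoxymethoxy)-4-methylbenzaldehyde, via aryllithium 8 (not isolated)
Conditions: LDA (1.1 equiv, commercial solution), THF, −78 °C; DMF (1.5 equiv), −78 °C; AcOH quench
Reagents that add atoms: N,N-dimethylformamide (DMF), CN(C)C=O
Why: Directed ortho-metalation takes the C–H flanked by F and OMOM, by far the most acidic and best coordinated site, the amide base deprotonates without bromine–lithium exchange, and DMF formylates the aryllithium at −78 °C before loss of LiF can set in.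

Step 6
Reactants: 9 3-bromo-2-fluoro-6-(methoxymethoxy)-4-methylbenzaldehyde
Product: 10 methyl 2-fluoro-3-formyl-4-(methoxymethoxy)-6-methylbenzoate
Conditions: Pd(OAc)2 (3 mol%), Xantphos (6 mol%), CO (1 atm), MeOH (10 equiv), Et3N (2 equiv), toluene, 75 °C
Reagents that add atoms: carbon monoxide, [C-]#[O+]; methanol, CO
Why: Palladium-catalysed alkoxycarbonylation of the aryl bromide, whose ortho neighbours are only F and CH3, tolerates aldehyde and acetal groups, and a weak amine base with little methanol in toluene keeps the newly activated fluoride from being displaced.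

Step 7
Reactants: 4 2,4-bis(methoxymethoxy)-6-methylphenol; 10 methyl 2-fluoro-3-formyl-4-(methoxymethoxy)-6-methylbenzoate
Product: 11 methyl 2-[2,4-bis(methoxymethoxy)-6-methylphenoxy]-3-formyl-4-(methoxymethoxy)-6-methylbenzoate
Conditions: K2CO3 (1.5 equiv), DMF, 75 °C, Ar
Reagents that add atoms: none
Why: Nucleophilic aromatic substitution (SNAr) should succeed because the fluoride is flanked by an ortho-formyl and an ortho-ester acceptor that stabilise the Meisenheimer adduct, and the electron-rich phenoxide attacks perpendicular to the ring plane so that the four ortho substituents are tolerated.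

Step 8
Reactants: 11 methyl 2-[2,4-bis(methoxymethoxy)-6-methylphenoxy]-3-formyl-4-(methoxymethoxy)-6-methylbenzoate
Product: 12 methyl 2-[3-bromo-4,6-bis(methoxymethoxy)-2-methylphenoxy]-3-formyl-4-(methoxymethoxy)-6-methylbenzoate
Conditions: NBS (1.0 equiv), MeCN, 0 °C
Reagents that add atoms: N-bromosuccinimide (NBS), O=C1CCC(=O)N1Br
Why: Electrophilic aromatic bromination of 3,5-dialkoxytoluene-type rings goes to the carbon para to one alkoxy group and next to the methyl group rather than to the crowded carbon between the two alkoxy groups, and ring C is deactivated by CHO and CO2Me.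

Step 9
Reactants: 12 methyl 2-[3-bromo-4,6-bis(methoxymethoxy)-2-methylphenoxy]-3-formyl-4-(methoxymethoxy)-6-methylbenzoate
Product: 13 methyl 2-(3-bromo-4,6-dihydroxy-2-methylphenoxy)-3-formyl-4-hydroxy-6-methylbenzoate
Conditions: conc. HCl (cat.), MeOH, 45 °C; aqueous work-up
Reagents that add atoms: none
Why: Acid-catalysed acetal exchange (MOM cleavage) in methanol frees the three phenols and binds each formaldehyde unit as unreactive dimethoxymethane, while the hindered ester, the aryl bromide and the diaryl ether are inert and the aldehyde is recovered on aqueous work-up.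

Step 10
Reactants: 14 methyl 2,4-dihydroxy-6-methylbenzoate (methyl orsellinate)
Product: 15 methyl 3-[(dimethylamino)methyl]-2,4-dihydroxy-6-methylbenzoate
Conditions: aq. HCHO (1.0 equiv), aq. Me2NH (1.0 equiv), EtOH, 0 °C to rt
Reagents that add atoms: formaldehyde, C=O; dimethylamine, CNC
Why: The Mannich reaction of 2,4-dihydroxyaryl carbonyl compounds takes place at C3, where both hydroxyls activate the ring and hydrogen-bond the iminium ion, whereas C5 is activated less and is flanked by the methyl group.

Step 11
Reactants: 13 methyl 2-(3-bromo-4,6-dihydroxy-2-methylphenoxy)-3-formyl-4-hydroxy-6-methylbenzoate; 15 methyl 3-[(dimethylamino)methyl]-2,4-dihydroxy-6-methylbenzoate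
Product: 17 methyl 2-{3-bromo-4,6-dihydroxy-5-[(2,6-dihydroxy-3-methoxycarbonyl-4-methylphenyl)methyl]-2-methylphenoxy}-3-formyl-4-hydroxy-6-methylbenzoate, via o-quinone methide 16 (not isolated)
Conditions: 13 (1.0 equiv), 15 (1.3 equiv, slow addition), 1,4-dioxane, 95 °C, Ar stream
Reagents that add atoms: none
Why: On heating, the O–H···N-bonded Mannich base 15 loses dimethylamine in a 1,4-elimination that is possible only because the benzylic carbon on C3 of ring A lies between the C2 and C4 hydroxyls, and the resulting o-quinone methide 16 is a soft acceptor at its exocyclic CH2. The ring B carbon between the two free hydroxyls of 13, the enol carbon of a masked 1,3-diketone, adds to this CH2 in a Michael/Friedel–Crafts sense, and proton shifts restore both benzene rings, which makes the C–C bond formation effectively irreversible at this temperature. The closest known reaction type is the thermal alkylation of phenols, naphthols and cyclic 1,3-dicarbonyl donors by o-quinone methides released from phenolic Mannich bases or o-hydroxybenzyl acetates, as used for methylene-bridged polyphenols. No ring is closed and no stereocentre is created, since the new bridge is a CH2 between two planar rings. The step needs site selectivity on ring B, monoalkylation, C- over O-alkylation and tolerance of five free phenols, the aldehyde and two esters: the bromine of 13 occupies the only other activated ring B carbon, so a single nucleophilic C–H is left and a second alkylation is impossible, the remaining aromatic C–H bonds of rings A and C are deactivated by their carbonyl groups, and O-alkylation or re-addition of the amine are reversible and drain to the C-alkylated product. Slow addition of 15 keeps 16 dilute against self-condensation, and the argon stream removes dimethylamine so that it neither recaptures 16 nor stays on the aldehyde.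

Step 12
Reactants: 17 methyl 2-{3-bromo-4,6-dihydroxy-5-[(2,6-dihydroxy-3-methoxycarbonyl-4-methylphenyl)methyl]-2-methylphenoxy}-3-formyl-4-hydroxy-6-methylbenzoate
Product: 18 praesorether F
Conditions: H2 (1 atm), 10% Pd/C, NaOAc (1.5 equiv), EtOAc–MeOH, rt
Reagents that add atoms: none
Why: Catalytic hydrogenolysis (hydrodehalogenation) of an aryl bromide over Pd/C with an acetate buffer should be much faster than reduction of the chelated, di-ortho-substituted aldehyde, and esters, diaryl ether and diarylmethane are inert.

**Compound list**
1 | 2,4-dihydroxy-6-methylbenzaldehyde | Cc1cc(O)cc(O)c1C=O | starting material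
2 | 2,4-bis(methoxymethoxy)-6-methylbenzaldehyde | Cc1cc(OCOC)cc(OCOC)c1C=O | intermediate
3 | 2,4-bis(methoxymethoxy)-6-methylphenyl formate | Cc1cc(OCOC)cc(OCOC)c1OC=O | intermediate
4 | 2,4-bis(methoxymethoxy)-6-methylphenol | Cc1cc(OCOC)cc(OCOC)c1O | intermediate
5 | 3-fluoro-5-methylphenol | Cc1cc(O)cc(F)c1 | starting material
6 | 4-bromo-3-fluoro-5-methylphenol | Cc1cc(O)cc(F)c1Br | intermediate
7 | 2-bromo-1-fluoro-5-(methoxymethoxy)-3-methylbenzene | Cc1cc(OCOC)cc(F)c1Br | intermediate
8 | [3-bromo-2-fluoro-6-(methoxymethoxy)-4-methylphenyl]lithium | Cc1cc(OCOC)c([Li])c(F)c1Br | intermediate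
9 | 3-bromo-2-fluoro-6-(methoxymethoxy)-4-methylbenzaldehyde | Cc1cc(OCOC)c(C=O)c(F)c1Br | intermediate
10 | methyl 2-fluoro-3-formyl-4-(methoxymethoxy)-6-methylbenzoate | COC(=O)c1c(C)cc(OCOC)c(C=O)c1F | intermediate
11 | methyl 2-[2,4-bis(methoxymethoxy)-6-methylphenoxy]-3-formyl-4-(methoxymethoxy)-6-methylbenzoate | COC(=O)c1c(C)cc(OCOC)c(C=O)c1Oc1c(C)cc(OCOC)cc1OCOC | intermediate
12 | methyl 2-[3-bromo-4,6-bis(methoxymethoxy)-2-methylphenoxy]-3-formyl-4-(methoxymethoxy)-6-methylbenzoate | COC(=O)c1c(C)cc(OCOC)c(C=O)c1Oc1c(C)c(Br)c(OCOC)cc1OCOC | intermediate
13 | methyl 2-(3-bromo-4,6-dihydroxy-2-methylphenoxy)-3-formyl-4-hydroxy-6-methylbenzoate | COC(=O)c1c(C)cc(O)c(C=O)c1Oc1c(C)c(Br)c(O)cc1O | intermediate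
14 | methyl 2,4-dihydroxy-6-methylbenzoate (methyl orsellinate) | COC(=O)c1c(C)cc(O)cc1O | starting material
15 | methyl 3-[(dimethylamino)methyl]-2,4-dihydroxy-6-methylbenzoate | COC(=O)c1c(C)cc(O)c(CN(C)C)c1O | intermediate
16 | methyl 2-hydroxy-6-methyl-3-methylidene-4-oxocyclohexa-1,5-diene-1-carboxylate (o-quinone methide of ring A, one of two tautomers) | COC(=O)C1=C(O)C(=C)C(=O)C=C1C | intermediate
17 | methyl 2-{3-bromo-4,6-dihydroxy-5-[(2,6-dihydroxy-3-methoxycarbonyl-4-methylphenyl)methyl]-2-methylphenoxy}-3-formyl-4-hydroxy-6-methylbenzoate | COC(=O)c1c(C)cc(O)c(Cc2c(O)c(Br)c(C)c(Oc3c(C=O)c(O)cc(C)c3C(=O)OC)c2O)c1O | intermediate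
18 | praesorether F | COC(=O)c1c(C)cc(O)c(Cc2c(O)cc(C)c(Oc3c(C=O)c(O)cc(C)c3C(=O)OC)c2O)c1O | target

**Total step count:** 12.
**Longest linear sequence:** 9 steps (steps 3, 4, 5, 6, 7, 8, 9, 11, 12, from 3-fluoro-5-methylphenol).

**Steps most likely to fail**

Step 11. The quinone methide may self-condense faster than it is captured. The bromine may be lost from ring B under amine and heat, so that site control disappears. The methylene bridge may also exchange between rings by retro-addition on prolonged heating. The fallback reverses the roles of donor and acceptor. Setting out from 13, a Mannich reaction (aq. HCHO, aq. Me2NH, EtOH, rt) at its only free activated carbon should give the ring B Mannich base methyl 2-{3-bromo-5-[(dimethylamino)methyl]-4,6-dihydroxy-2-methylphenoxy}-3-formyl-4-hydroxy-6-methylbenzoate F1. Heating this with a large excess of cheap 14 in dioxane should expel dimethylamine to the ring B o-quinone methide F2. C3 of 14 (the site that reacts in step 10) then captures it, and the route is rejoined at 17.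

Step 7. Addition to the crowded fluoride may be sluggish, the phenoxide may attack the aldehyde or ester instead, or the electron-rich phenoxide may be oxidised by air. The fallback forms the ether before the ester is in place. Setting out from 4 and 9 (Cs2CO3, DMA, 120 °C), the fluoride is flanked only by the flat formyl group and a compact bromine. This should give the bromo diaryl ether 2-[2,4-bis(methoxymethoxy)-6-methylphenoxy]-3-bromo-6-(methoxymethoxy)-4-methylbenzaldehyde F3. Palladium-catalysed methoxycarbonylation can then be forced (Pd(dppf)Cl2, CO 10 bar, MeOH, Et3N, 110 °C), because no displaceable fluoride is left. The route is rejoined at 11.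

Step 12. The aldehyde may be over-reduced (to the alcohol and on to methyl by hydrogenolysis), or the hydrogenolysis may stall through adsorption of the polyphenol on the catalyst. The fallback replaces catalytic hydrogenolysis by ionic reductive debromination. Setting out from 17, treatment with Na2SO3 in MeOH–H2O at rt relies on ipso-protonation of the very electron-rich ring at the C–Br carbon (para to one hydroxyl and ortho to the other). Sulfite then attacks bromine, the classical way to strip such bromines from bromoresorcinols. Any bisulfite addition to the aldehyde is reversed on acidic work-up. The route is rejoined at 18 without a new compound.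

**Further compounds**
F1 | step 11 | methyl 2-{3-bromo-5-[(dimethylamino)methyl]-4,6-dihydroxy-2-methylphenoxy}-3-formyl-4-hydroxy-6-methylbenzoate | COC(=O)c1c(C)cc(O)c(C=O)c1Oc1c(C)c(Br)c(O)c(CN(C)C)c1O
F2 | step 11 | methyl 2-[(3-bromo-6-hydroxy-2-methyl-5-methylidene-4-oxocyclohexa-1,5-dien-1-yl)oxy]-3-formyl-4-hydroxy-6-methylbenzoate (ring B o-quinone methide) | COC(=O)c1c(C)cc(O)c(C=O)c1OC1=C(O)C(=C)C(=O)C(Br)=C1C
F3 | step 7 | 2-[2,4-bis(methoxymethoxy)-6-methylphenoxy]-3-bromo-6-(methoxymethoxy)-4-methylbenzaldehyde | O=Cc1c(OCOC)cc(C)c(Br)c1Oc1c(C)cc(OCOC)cc1OCOC
F0 | step 12 | none | none
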